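A direct plan would iodinate 2,6-dimethoxy-4-methylbenzaldehyde A1 to its 3-iodide A2 and join A2, carbon monoxide and benzyl 2,4-dihydroxy-3,6-dimethylbenzoate A3 under palladium catalysis to the formyl depside ester A4, then hydrogenolyse to the acid A5 and reduce the aldehyde. Its weakest steps would be:
- the carbonylative esterification, because acyl–oxygen bond formation at a carbon flanked by OMe and CH3, with an ortho-substituted phenol, would be without precedent;
- the hydrogenolysis of the benzyl ester beside a free aryl aldehyde, because over-reduction to CH3 would threaten;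
- the closing borohydride reduction, because it would be a step of its own that adds length but no complexity.

**Strategy.** The route would rest on making ring A last, around an ester that already exists. In ring A, C2(OMe)–C3(CH2O)–C4(OMe)–C5(H) has the pattern of a 2-substituted 1,3-dimethoxycyclohexa-1,3-diene, and C1(CO2Ar)–C6(CH3) that of a but-2-ynoate. The depside C(acyl)–O bond would therefore be made on but-2-ynoic acid, whose acyl carbon has no ortho neighbours. One Alder–Rickert cycloaddition with loss of ethylene would then form C1–C2 and C5–C6 and deliver ring A with all five substituents and both methyl ethers in place. No hindered esterification, no aryl–palladium step and no aldehyde would occur, and a single hydrogenolysis would finish.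

Key step: step 4

Remark: the target has no stereocentre, so no stereocontrol is needed; compounds 1, 3 and 5 are taken to be purchasable.

**Step 1**
Reactants: 1 2,4-dihydroxy-3,6-dimethylbenzoic acid
Product: 2 benzyl 2,4-dihydroxy-3,6-dimethylbenzoate
Conditions: BnBr (1.05 equiv), KHCO3, DMF, rt
Reagents that add atoms: benzyl bromide BrCc1ccccc1
Why: Carboxylate O-alkylation (SN2): bicarbonate should deprotonate only the carboxylic acid, so that both phenols stay free and only the benzyl ester forms; no stereocentre is formed.

**Step 2**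
Reactants: 2 benzyl 2,4-dihydroxy-3,6-dimethylbenzoate; 3 but-2-ynoic acid
Product: 4 benzyl 4-(but-2-ynoyloxy)-2-hydroxy-3,6-dimethylbenzoate
Conditions: DCC (1.1 equiv), DMAP (5 mol %), CH2Cl2, −10 °C to rt
Reagents that add atoms: none
Why: Steglich esterification: the 4-OH should be acylated selectively because the 2-OH is held in a hydrogen bond to the ester carbonyl between two ortho substituents, and the acyl carbon of 3 sits on an sp carbon without ortho neighbours, so the future depside C(acyl)–O bond should form without steric penalty; no stereocentre is formed.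

**Step 3**
Reactants: 5 1,5-dimethoxycyclohexa-1,4-diene
Product: 7 6-[(benzyloxy)methyl]-1,5-dimethoxycyclohexa-1,4-diene, via (2,6-dimethoxycyclohexa-2,5-dien-1-yl)lithium 6 (not isolated)
Conditions: t-BuLi (1.0 equiv), THF/HMPA, −78 °C; BnOCH2Cl, −78 to −20 °C; pH 7 buffer
Reagents that add atoms: tert-butyllithium [Li]C(C)(C)C (lithium, present in 6 only); benzyl chloromethyl ether ClCOCc1ccccc1
Why: Metalation–alkylation of a Birch-type diene: tert-butyllithium should remove a proton from C6, the doubly allylic CH2 between the two methoxy-bearing carbons (a pentadienyl anion with both OMe groups on nodal carbons), and the anion should be alkylated at this central carbon by the α-chloro ether (SN2); C6 of 7 lies on a mirror plane and is no stereocentre.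

**Step 4**
Reactants: 7 6-[(benzyloxy)methyl]-1,5-dimethoxycyclohexa-1,4-diene; 4 benzyl 4-(but-2-ynoyloxy)-2-hydroxy-3,6-dimethylbenzoate
Product: 10 benzyl 4-({3-[(benzyloxy)methyl]-2,4-dimethoxy-6-methylbenzoyl}oxy)-2-hydroxy-3,6-dimethylbenzoate, via 2-[(benzyloxy)methyl]-1,3-dimethoxycyclohexa-1,3-diene 8 (not isolated), via bicyclo[2.2.2]octa-2,5-diene cycloadduct 9 (not isolated)
Conditions: 7 (2 equiv), RhCl(PPh3)3 (1 mol %), toluene, 80 °C, then passed through basic alumina; 4, 2,6-di-tert-butyl-4-methylpyridine (5 mol %), o-xylene, 160 °C, sealed tube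
Reagents that add atoms: none
Why: Monovalent rhodium should move one enol-ether double bond of 7 into conjugation through C6 to give the s-cis-locked diene 8 with both enol ethers kept; 8 should then add to the ynoate of 4 in a normal-demand [4+2] cycloaddition, and the bicyclo[2.2.2]octadiene 9 should lose its CH2CH2 bridge as ethylene in a retro-Diels–Alder step driven by aromatisation (Alder–Rickert reaction). The closest known reaction type is the Alder–Rickert synthesis of 2,4-dimethoxy-6-alkylbenzoates from 1,3-dimethoxycyclohexa-1,3-dienes and alk-2-ynoates. Ring A is closed by intermolecular [4+2] cycloaddition, which forms its C1–C2 and C5–C6 bonds, and is unmasked by the cycloreversion. The two bridgehead stereocentres of 9 are fixed only relative to each other by the bicyclic frame, are racemic and vanish with the ethylene, so 10 has no stereocentre. The step needs one regiochemistry, which the substrates secure: the unsubstituted diene terminus C4 carries the largest HOMO coefficient (β to the 3-OMe, δ to the 1-OMe) and should bond to the methyl-bearing β-carbon of the ynoate, so that C1(OMe) bonds to the carbon bearing the aryl ester and the CH2OBn carbon ends between the two methoxy groups. The aryl ester is only a spectator, since its C(acyl)–O bond was made in step 2, and the chelated 2-OH and the benzyl ester of ring B should be thermally inert.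

**Step 5**
Reactants: 10 benzyl 4-({3-[(benzyloxy)methyl]-2,4-dimethoxy-6-methylbenzoyl}oxy)-2-hydroxy-3,6-dimethylbenzoate
Product: 11 2-hydroxy-4-{[3-(hydroxymethyl)-2,4-dimethoxy-6-methylbenzoyl]oxy}-3,6-dimethylbenzoic acid
Conditions: H2 (1 atm), 10% Pd/C, EtOAc, rt, stopped after uptake of 2 equiv
Reagents that add atoms: none
Why: Catalytic hydrogenolysis: the benzyl ester and the benzyl ether should both be cleaved at their unhindered PhCH2–O bonds, whereas the ring A benzylic C–O bond (shielded by two ortho methoxy groups), the aryl ester and the arenes should stay; no stereocentre is involved.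

**Compound list**
1 | 2,4-dihydroxy-3,6-dimethylbenzoic acid | Cc1cc(O)c(C)c(O)c1C(=O)O | starting material
2 | benzyl 2,4-dihydroxy-3,6-dimethylbenzoate | Cc1cc(O)c(C)c(O)c1C(=O)OCc1ccccc1 | intermediate
3 | but-2-ynoic acid | CC#CC(=O)O | starting material
4 | benzyl 4-(but-2-ynoyloxy)-2-hydroxy-3,6-dimethylbenzoate | CC#CC(=O)Oc1cc(C)c(C(=O)OCc2ccccc2)c(O)c1C | intermediate
5 | 1,5-dimethoxycyclohexa-1,4-diene | COC1=CCC=C(OC)C1 | starting material
6 | (2,6-dimethoxycyclohexa-2,5-dien-1-yl)lithium | [Li]C1C(OC)=CCC=C1OC | intermediate (not isolated)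
7 | 6-[(benzyloxy)methyl]-1,5-dimethoxycyclohexa-1,4-diene (achiral) | COC1=CCC=C(OC)C1COCc1ccccc1 | intermediate
8 | 2-[(benzyloxy)methyl]-1,3-dimethoxycyclohexa-1,3-diene | COC1=C(COCc2ccccc2)C(OC)=CCC1 | intermediate (not isolated)
9 | benzyl 4-({6-[(benzyloxy)methyl]-1,5-dimethoxy-3-methylbicyclo[2.2.2]octa-2,5-diene-2-carbonyl}oxy)-2-hydroxy-3,6-dimethylbenzoate (racemic, transient; relative configuration of the bridgeheads fixed by the ring system) | COC12CCC(C(OC)=C1COCc1ccccc1)C(C)=C2C(=O)Oc1cc(C)c(C(=O)OCc2ccccc2)c(O)c1C | intermediate (not isolated)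
10 | benzyl 4-({3-[(benzyloxy)methyl]-2,4-dimethoxy-6-methylbenzoyl}oxy)-2-hydroxy-3,6-dimethylbenzoate | COc1cc(C)c(C(=O)Oc2cc(C)c(C(=O)OCc3ccccc3)c(O)c2C)c(OC)c1COCc1ccccc1 | intermediate
11 | 2-hydroxy-4-{[3-(hydroxymethyl)-2,4-dimethoxy-6-methylbenzoyl]oxy}-3,6-dimethylbenzoic acid (achiral) | COc1cc(C)c(C(=O)Oc2cc(C)c(C(=O)O)c(O)c2C)c(OC)c1CO | target

Total step count: 5. Longest linear sequence: 4 steps (steps 1, 2, 4 and 5).

**Steps most likely to fail**

Step 4. The cycloaddition of the β-methyl ynoate may be slower than the decay of dienyl ether 8 by loss of methanol or benzyl alcohol with aromatisation, which the phenolic OH of 4 may promote. The fallback sets out from 7 and comes back at 10; it builds ring A on a small, robust ynoate under forcing conditions and makes the depside ester afterwards. 7 would be conjugated as in step 4 and heated with an excess of neat methyl but-2-ynoate at 180 °C. Through 8 and the cycloadduct methyl 6-[(benzyloxy)methyl]-1,5-dimethoxy-3-methylbicyclo[2.2.2]octa-2,5-diene-2-carboxylate F1, this should give methyl 3-[(benzyloxy)methyl]-2,4-dimethoxy-6-methylbenzoate F2. Saponification (KOH, aqueous DMSO, 90 °C) would give 3-[(benzyloxy)methyl]-2,4-dimethoxy-6-methylbenzoic acid F3. 1-Chloro-N,N,2-trimethylprop-1-en-1-amine in CH2Cl2 would convert it under neutral conditions into 3-[(benzyloxy)methyl]-2,4-dimethoxy-6-methylbenzoyl chloride F4. F4 with 2 (Et3N, DMAP, CH2Cl2) should acylate the free 4-OH and give 10.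

Step 5. Hydrogenolysis may go on to the ring A benzylic C–O bond once the free acid is present, which would turn the CH2O group into CH3. The fallback sets out from 10 and comes back at 11; it removes the ether oxidatively instead of reductively. 10 would be hydrogenated over Pd/C in EtOAc in the presence of pyridine, which should stop at the benzyl ester and give 4-({3-[(benzyloxy)methyl]-2,4-dimethoxy-6-methylbenzoyl}oxy)-2-hydroxy-3,6-dimethylbenzoic acid F5. DDQ in wet CH2Cl2 should then oxidise the ether at the electron-rich ring A benzylic carbon and release 4-[(3-formyl-2,4-dimethoxy-6-methylbenzoyl)oxy]-2-hydroxy-3,6-dimethylbenzoic acid F6 together with benzyl alcohol. NaBH4 (THF/MeOH, 0 °C, work-up at pH 3) would reduce F6 to 11.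

Step 3. Proton transfer from product 7 to unreacted 6, followed by loss of benzyl alcoholate from the new anion (E1cB), or attack of the anion through its terminal carbons, may erode the alkylation. The fallback sets out from 5 and comes back at 7; it brings in the carbon and the benzyl group separately. 6 would be made as in step 3 and quenched at −78 °C with gaseous formaldehyde to give (2,6-dimethoxycyclohexa-2,5-dien-1-yl)methanol F7, whose alkoxide oxygen is a poor leaving group. F7 would then be benzylated on oxygen (NaH, BnBr, Bu4NI, THF, 0 °C) to give 7.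

**Further compounds**
F1 | step 4 | methyl 6-[(benzyloxy)methyl]-1,5-dimethoxy-3-methylbicyclo[2.2.2]octa-2,5-diene-2-carboxylate (racemic, transient) | COC12CCC(C(OC)=C1COCc1ccccc1)C(C)=C2C(=O)OC
F2 | step 4 | methyl 3-[(benzyloxy)methyl]-2,4-dimethoxy-6-methylbenzoate | COC(=O)c1c(C)cc(OC)c(COCc2ccccc2)c1OC
F3 | step 4 | 3-[(benzyloxy)methyl]-2,4-dimethoxy-6-methylbenzoic acid | OC(=O)c1c(C)cc(OC)c(COCc2ccccc2)c1OC
F4 | step 4 | 3-[(benzyloxy)methyl]-2,4-dimethoxy-6-methylbenzoyl chloride | ClC(=O)c1c(C)cc(OC)c(COCc2ccccc2)c1OC
F5 | step 5 | 4-({3-[(benzyloxy)methyl]-2,4-dimethoxy-6-methylbenzoyl}oxy)-2-hydroxy-3,6-dimethylbenzoic acid | COc1cc(C)c(C(=O)Oc2cc(C)c(C(=O)O)c(O)c2C)c(OC)c1COCc1ccccc1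
F6 | step 5 | 4-[(3-formyl-2,4-dimethoxy-6-methylbenzoyl)oxy]-2-hydroxy-3,6-dimethylbenzoic acid | COc1cc(C)c(C(=O)Oc2cc(C)c(C(=O)O)c(O)c2C)c(OC)c1C=O
F7 | step 3 | (2,6-dimethoxycyclohexa-2,5-dien-1-yl)methanol | COC1=CCC=C(OC)C1CO
A1 | direct plan | 2,6-dimethoxy-4-methylbenzaldehyde | COc1cc(C)cc(OC)c1C=O
A2 | direct plan | 3-iodo-2,6-dimethoxy-4-methylbenzaldehyde | COc1cc(C)c(I)c(OC)c1C=O
A3 | direct plan | benzyl 2,4-dihydroxy-3,6-dimethylbenzoate | Cc1cc(O)c(C)c(O)c1C(=O)OCc1ccccc1
A4 | direct plan | benzyl 4-[(3-formyl-2,4-dimethoxy-6-methylbenzoyl)oxy]-2-hydroxy-3,6-dimethylbenzoate | COc1cc(C)c(C(=O)Oc2cc(C)c(C(=O)OCc3ccccc3)c(O)c2C)c(OC)c1C=O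
A5 | direct plan | 4-[(3-formyl-2,4-dimethoxy-6-methylbenzoyl)oxy]-2-hydroxy-3,6-dimethylbenzoic acid | COc1cc(C)c(C(=O)Oc2cc(C)c(C(=O)O)c(O)c2C)c(OC)c1C=O
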